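I decided to carry one number from the two earlier runs to the new flask, and to find it by sorting what happens by time scale.

| setting | noon | dusk | flask |
|---|---|---|---|
| substrate | 0.20 M | 0.20 M | 0.20 M |
| precatalyst | 0.20 mM | 0.30 mM | 0.40 mM |
| remark | run made earlier | run made earlier |  |
| time |  |  | 40 h |

| run | time / h | catalyst intermediate / % | substrate / % | target / % |
|---|---|---|---|---|
| noon | 2.50 | 1.6 | 78.7 | 1.1 |
| noon | 4.00 | 1.2 | 71.1 | 0.8 |
| noon | 6.00 | 1.3 | 60.8 | 2.5 |
| noon | 10.0 | 0.1 | 53.6 | 4.9 |
| noon | 15.0 | 1.1 | 45.0 | 9.8 |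
| noon | 20.0 | 0.9 | 41.8 | 14.0 |
| noon | 30.0 | 0 | 39.1 | 20.7 |
| dusk | 5.00 | 0 | 65.3 | 3.0 |
| dusk | 10.0 | 2.8 | 47.8 | 8.3 |
| dusk | 15.0 | 0 | 42.9 | 14.7 |
| dusk | 20.0 | 0 | 40.6 | 18.6 |
| dusk | 25.0 | 0.9 | 35.2 | 24.5 |
| dusk | 30.0 | 0 | 32.7 | 30.0 |

(scatter of a reading: 1 percentage point)

- a reading or a percentage of substrate is of its free form alone

- the largest share of what was charged as substrate, at 40 h belongs to (target / catalyst intermediate / substrate)
- the largest share itself, whichever of these holds it, in percent of the substrate charged

The catalyst intermediate never read above 2.8 %, so I left it out. In the noon run, substrate, target and intermediate summed to 58.6 % by 10.0 h and to 59.8 % at 30.0 h, so an unseen store had filled by the first of these times and read about level between the two. In the noon run at 30.0 h, substrate read half of what was not target.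

The next rung is the drain of that material into target, which I treated as a pseudo-first-order decay, so in each run I took the slope of ln(1 − target) from 15.0 h to 30.0 h and divided it by the charge of precatalyst:

noon: 42.9 L mol⁻¹ h⁻¹

dusk: 43.9 L mol⁻¹ h⁻¹

Their mean, 43.4 L mol⁻¹ h⁻¹, is my drain constant: the fraction of non-target material becoming target per hour, per unit of [precatalyst] charged. Traced back, the two lines start about 2.96 h late. For the new flask:

drain time = 57.6 h

target = 47.5 %

substrate = 25.9 %

So I expected target to lead, ahead of substrate.

The forecast, opening with "The balance is the key", named target at 45 %, within 38 % to 52 %.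

The flask gave target at 49.9 %, with substrate at 22.7 %.

    catalyst intermediate → free catalyst + target (k = 80.0 h⁻¹)
    substrate ⇌ dormant form (K = 0.980, k = 0.110 h⁻¹)
    substrate + free catalyst → catalyst intermediate (k = 140 L mol⁻¹ h⁻¹)
    precatalyst ⇌ free catalyst (K = 10.0, k = 0.100 h⁻¹)

Run backwards, the flask's 49.9 % gives a drain constant of 46.6 L mol⁻¹ h⁻¹, above the 43.4 L mol⁻¹ h⁻¹ I read. The neighbouring flask is the same one read at 6.0 d. With 43.4 L mol⁻¹ h⁻¹ my reckoning gives it 91.4 % target, while the simulation gives 95.1 %, which corresponds to a constant of 53.3 L mol⁻¹ h⁻¹. At that reading its free catalyst stood at 90.3 % of the catalyst charged, against 72.5 % in the same flask at 20.0 h.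

The readings were computed with made-up constants; scatter was added.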